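Open a ledger for the partner, the limiting reagent of the north-west run, where 21 mM stands against 28 mM of starting material, and book each mole of it to an account.

| flask | starting material | partner | second substrate | temperature | remark | time |
|---|---|---|---|---|---|---|
| south-west | 28 mM | 14 mM | 28 mM | 5 °C | run made earlier |  |
| north-west | 28 mM | 21 mM | 28 mM | 40 °C | run made earlier |  |
| grey | 28 mM | 28.0 mM | 28.0 mM | 40 °C |  | 80 min |
| red | 28 mM | 28.0 mM | 28.0 mM | 10 °C |  | 80 min |
| violet | 28 mM | 28.0 mM | 28.0 mM | 70 °C |  | 80 min |

| run | time / min | target / % | starting material / % |
|---|---|---|---|
| south-west | 60.0 | 7.5 | 92.5 |
| south-west | 150 | 12.1 | 86.9 |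
| south-west | 240 | 14.4 | 83.2 |
| south-west | 300 | 18.7 | 80.9 |
| north-west | 12.0 | 28.0 | 71.6 |
| north-west | 25.0 | 37.6 | 63.3 |
| north-west | 40.0 | 40.1 | 59.9 |
| north-west | 50.0 | 37.2 | 59.9 |

(standard deviation of a reading: 1 percentage point)

1. which flask leads in amount of target, in percent of the starting material charged ("all alike" within 1.5 percentage points) (grey / red / violet / all alike)
2. how much target is there at the end, in percent of the starting material charged: grey
3. how much target is there at the end, in percent of the starting material charged: red
4. how much target is there at the end, in percent of the starting material charged: violet

The north-west run gives us the first page. Starting material reads 59.9 % at 40.0 min and 59.9 % at 50.0 min, so that run has stopped, with target reading 40.1 % of the starting material charged. Turned to the partner's own charge, this first entry is 0.535, and we call it the partner yield: the fraction of the partner charged that stands as target when a run stops. The second entry is the remainder, 0.465, which the readings do not show, since starting material and target together already make up the charge of starting material. It can be booked in two ways: as free partner held back by a reverse step, or as partner consumed on paths that make no target. The readings do not separate these, so we commit to the second as our own wager, enter no free partner, and the books close.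

Suppose each way out is first order in partner. Partner then cancels from the ratio of the ways out at any moment, but that ratio still follows starting material and second substrate, and both of these fall as a run goes on. Carrying the partner yield to another charge of partner is therefore a rough wager, meant for a modest step with the temperature and the other charges held. Grey has the temperature and the other charges of the north-west run, with 28.0 mM of partner instead of 21 mM, so we expect target at 53.5 % of the starting material charged. This yield was read at 40 °C, so it gives us no figure for red or violet.

The forecast names violet as the leader, with 48 % for grey, 23 % for red and 53 % for violet. It books the remainder the other way, as “partner not exhausted”, and our figure for grey stands above its figure.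

Grey leads with 52.3 %, ahead of violet at 38.0 % and red at 23.2 %. The steps are these:

    starting material + partner → target (k = 0.0390 M⁻¹ s⁻¹, Ea = 66.0 kJ mol⁻¹)
    second substrate + partner → second product (k = 0.0150 M⁻¹ s⁻¹, Ea = 45.0 kJ mol⁻¹)
    second substrate ⇌ dormant form (K = 3.80, k = 2.20 × 10⁻⁴ s⁻¹, Ea = 94.0 kJ mol⁻¹, ΔH = 41.0 kJ mol⁻¹)
    second substrate + target ⇌ idle adduct, settled at all times (K = 1500 M⁻¹, ΔH = −41.0 kJ mol⁻¹)
    partner → decomposed reagent (k = 4.70 × 10⁻⁴ s⁻¹, Ea = 96.0 kJ mol⁻¹)
    (constants at 40 °C)

Grey's partner yield comes to 0.523 against the carried 0.535, and its partner stands at 0.34 % of its own charge after 80.0 min. The same flask run at 65 °C has a partner yield of 0.406, below the carried value; there partner stands at 0 %, and decomposed reagent holds 0.526 of the partner charged.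

The data were generated by integration on assumed constants; noise was put on by code.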